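Readings and results are calculated with constants of no real substance, noise included.

- Two questions stand here, and both ask for the rate at one mark of conversion, so what you compare is flasks at the same entry in the books, not at the same hour.

| flask | starting material | partner | precatalyst | remark |
|---|---|---|---|---|
| amber | 0.28 M | 0.30 M | 0.40 mM | run made earlier |
| red | 0.44 M | 0.30 M | 0.40 mM | run made earlier |
| grey | 0.20 M | 0.45 M | 0.40 mM | run made earlier |
| flask | 0.20 M | 0.300 M | 0.40 mM |  |

| run | time / h | product / % |
|---|---|---|
| amber | 1.00 | 0 |
| amber | 1.50 | 0 |
| amber | 2.50 | 0.6 |
| amber | 4.00 | 0.9 |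
| amber | 8.00 | 1.9 |
| amber | 12.0 | 3.1 |
| red | 1.00 | 0 |
| red | 1.50 | 0 |
| red | 2.50 | 1.4 |
| red | 4.00 | 0 |
| red | 8.00 | 0 |
| red | 12.0 | 1.9 |
| grey | 1.00 | 0.2 |
| grey | 2.00 | 0.1 |
| grey | 3.00 | 0.3 |
| grey | 6.00 | 1.2 |
| grey | 12.0 | 5.6 |

(standard deviation of a reading: 0.5 percentage points)

- factor on the rate of making product when 30% of the starting material are converted if precatalyst is charged twice over
- factor on the rate when 30% of the starting material are converted if precatalyst is charged at 4.0 mM instead

- no earlier run changes the charge of precatalyst; that part of a forecast is a guess

- Keep the ledger of the starting material, the limiting reagent, at 0.20 M against 0.300 M of partner. At the mark, 0.0600 M of it has been converted and 0.140 M stays as [starting material], whatever the precatalyst charge.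
- So the entry is the same for a larger charge, which on my reckoning reaches it sooner. How much sooner depends on how product grows with time.
- The grey run goes from 1.2% at 6.00 h to 5.6% at 12.0 h, which reads as product growing as time to the power n = 2.22. A scatter of 0.5 percentage points on the smaller reading leaves n loose.
- I assume that product in the flask goes as charge times that power of time, since no run varies the charge, although the grey run holds more partner than the flask. A charge larger by a factor f then reaches the entry earlier by f to the power of the inverse of n, and the rate at the entry rises by f to that same power.
- That power is the mark order, the exponent on the charge in the rate at a given conversion: 0.450. My reckoning gives 1.37 for the doubled charge and 2.82 at 4.0 mM.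
- The forecast stands higher than my reckoning, at 1.8 (1.3 to 2.4) and 7 (3 to 13), shaded below its default that “rate roughly proportional to catalyst is the default”.
- The flask gives 1.51 and 3.67.

    catalyst intermediate C → free catalyst + product (k = 58.2 h⁻¹)
    partner + precatalyst → free catalyst + spent reagent (k = 0.0626 L mol⁻¹ h⁻¹)
    starting material + free catalyst → catalyst intermediate A (k = 218 L mol⁻¹ h⁻¹)
    catalyst intermediate A ⇌ catalyst intermediate B (K = 0.829, k = 54.5 h⁻¹)
    partner + catalyst intermediate B ⇌ catalyst intermediate C (K = 12.0 L mol⁻¹, k = 3530 L mol⁻¹ h⁻¹)

- In this flask the half-life of the precatalyst at the charged [partner] is 36.9 h, close to the 40.0 h at which the mark falls, and 80.0% of the precatalyst still stood at 12.0 h. Read back through the same rule, the flask's factors give a mark order of 0.595 for the doubled charge and 0.564 at 4.0 mM, against 0.450 from the grey run.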